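## The problem

Mollicellin A (21) is a depsidone. Two benzene rings, ring A (the formyl-bearing benzoate ring) and ring B (the benzene ring of the chromanone), are joined twice, by an aryl ester and by a diaryl ether, and these two bridges close the seven-membered dioxepinone. Ring B also carries a fused 2,2-dimethylpyran-4-one. There is no stereocentre, so the task is purely regiochemical: each ring has a single hydrogen and five different substituents in a fixed order. The ether oxygen is flanked on ring A by the formyl and ester carbons and on ring B by a methyl group and the ester oxygen, so joining two finished rings at this oxygen would mean making a tetra-ortho-substituted diaryl ether. The groups that dislike rough treatment are: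

- the aryl ester of the dioxepinone (opened by nucleophiles and base, so best made last);
- the salicylaldehyde (best carried as an acetal);
- the chromanone (enolisable, able to open by retro-oxa-Michael reaction, and an aryl ketone chromophore);
- the free ring A phenol.

The enabling feature shows when ring A is numbered as a benzoate: C1 ester carbon, C2 aryloxy, C3 formyl, C4 hydroxyl, C5 hydrogen, C6 methyl. The C4 hydroxyl and the C2 aryloxy group are meta, C3 lies between them, and the C1 ester carbon sits next to C2. This is the pattern produced when a vinylketene bearing the carboxyl carbon (C4, C1, C6, C5) adds across an aryl ynol ether (C2, C3).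

## Retrosynthesis

**Lactone last.** The ester C–O bond of the dioxepinone in 21 is cut first, together with unmasking of the aldehyde, which leads back through acetal 20 to seco acid 19. This bond is the most fragile one in the target. Its closure is intramolecular across a diaryl ether hinge, so the forward reaction only has to activate a carboxyl group next to a phenol that is already held in place.

**One deprotection.** Seco acid 19 comes from 18, in which the carboxyl group and the ring B hydroxyl are both benzylated. A single hydrogenolysis then frees the two partners of the lactonisation. The acetal keeps the aldehyde out of reach of the ketene chemistry that precedes it.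

**Ring A as a whole (key cut).** In 18 the bonds C1–C2, C3–C4 and C4–C5 of ring A are cut, giving the aryl ynol ether 13 and the diazo keto ester 4. The neighbouring cut, the diaryl ether between two complete rings, would demand a coupling at two doubly ortho-substituted positions. Building ring A onto an oxygen that ring B already carries reduces the ether problem to attaching an alkyne to a phenol. The precursors are far simpler: 4 has five skeletal carbons and 13 is a chromanone with one extra three-carbon chain. The forward reaction must generate vinylketene 14 from 4, add it to 13 with the ketene carbonyl carbon on the acetal-bearing alkyne carbon, and carry the cyclobutenone 15 through ring opening (16) and 6π closure (17) to the phenol.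

**Ynol ether.** The C(sp)–O bond of 13 is traced through the (Z)-bromoenol ether 12 to phenol 11 and the dibromoalkene 6, which is one olefination away from the acetal aldehyde 5. This joins the alkyne to oxygen without organolithium reagents, which the chromanone would not tolerate. The forward coupling has to work on a phenol with two ortho substituents.

**Ring B.** In 11 the pyranone is cut at O1–C2 and C2–C3 (Kabbe condensation of the acetophenone 10 with acetone). The C6 oxygen of 10 is cut next: it sits para to the chelated phenol of 8, which is where an Elbs persulfate oxidation places it. Compound 8 is the mono-benzyl ether of the purchasable acetophenone 7. Oxygenating after the chromanone is formed would leave two activated positions competing; doing it on 8 leaves no choice.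

**Diazo ester.** Compound 4 is cut at the bond between the diazo carbon and the ketone carbon. This gives benzyl diazoacetate 1 and methacrolein 2, joined as the diazo alcohol 3 and then oxidised. The route avoids the diazo-free vinyl β-keto ester, which polymerises easily.

## Roads not taken

**Alternative 1: oxidative closure of a depside.** The cut is the diaryl ether C–O bond alone. The precursor is the depside A1, an ester of the ring A acid with a ring B phenol that still has a hydrogen where the ether oxygen will sit. In the forward step the ring B phenol is oxidised by two electrons (at an anode or with a hypervalent iodine oxidant). The ortho hydroxyl of ring A then attacks the carbon para to the ring B hydroxyl and closes the dioxepinone to give A2, and oxa-Michael closure of the enone completes the pyranone of 21.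

- Merits: it is biomimetic and by far the shortest road. The ether forms at a C–H bond with no halide, no alkyne and hardly any protecting groups. In step count it is clearly better than the chosen plan.
- Weak points: the phenol to be oxidised is chelated to an enoyl ketone and therefore electron-poor. The enone and the formyl resorcinol of ring A are competing sites. The attack must occur at a carbon flanked by a methyl group and the ester oxygen, in a seven-membered closure that competes with solvent capture, spiro-cyclisation and cleavage of the labile depside ester.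
- Comparison: against the brevity, the chosen plan offers an ether oxygen that is fixed on ring B from 11 onwards, ring A construction steered by the polarity of its two partners, and failure modes confined to single steps that can be replaced.

**Alternative 2: cyclotrimerisation of three alkynes.** The cut removes three C–C bonds of ring A and the dioxepinone ring at once. The precursor is diyne A3, in which an ynol ether and a but-2-ynoate ester hang from the two oxygens of the ring B catechol; the third alkyne is A4. A transition-metal-catalysed [2+2+2] reaction would give A5.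

- Merits: the largest gain in complexity per step. The ester is made early by simple acylation, so no seco acid and no late lactonisation are needed. In this respect it is better than the chosen plan.
- Weak points: the five-atom tether must deliver a seven-membered ring, a much less common case than five- or six-membered tethers. The orientation of A4 (ethoxy carbon next to the acetal carbon) rests only on steric and electronic bias in a crowded metallacycle. The aryl butynoate of A3 is a strong acylating agent that must coexist with an ynol ether. After the key step the silyl group has to be removed and the ethyl ether cleaved without opening the lactone.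
- Comparison: the chosen plan sets against this a regiochemistry that follows from ketene and ynol ether polarity with no orientation to control, a free hydroxyl delivered directly, and simpler precursors.

**Alternative 3: aryloxypyrone plus alkoxyalkyne.** The cut removes two C–C bonds of ring A. The fully substituted 2-pyrone A6, which carries the ring B aryloxy group at C-4, would react with A7 by [4+2] cycloaddition and decarboxylative aromatisation to give A8.

- Merits: the aryl–oxygen bond is made by addition–elimination at an activated pyrone carbon, which is more tolerant of a hindered phenol than the vinylation used in steps 7 and 8 of the chosen route. No diazo compound and no light are needed. On the robustness of the C–O bond formation it is at least as good as the chosen plan.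
- Weak points: a tetrasubstituted pyrone is a sluggish diene and needs temperatures at which A7 is volatile and thermally labile. The required orientation puts the nucleophilic CH carbon on C-6, which bears a methyl group; the C-5 ester favours this but does not secure it. Only two ring bonds form in the key step, the pyrone needs its own multistep synthesis, and the ethyl ether in A8 costs a selective dealkylation.
- Comparison: the chosen plan forms three ring bonds from two small fragments, gives the free phenol, and needs one step fewer after the key event. It has to accept the less certain ynol ether synthesis in return.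

Key step: step 9

Assumption: benzyl diazoacetate (1) and 2,2-diethoxyacetaldehyde (5) are taken as purchasable. Compounds 3 and 15 are racemic and lose their stereocentre in the next event, so no stereocontrol is needed.

## Route

Step 1
Reactants: 1 benzyl diazoacetate; 2 methacrolein (2-methylprop-2-enal)
Product: 3 benzyl 2-diazo-3-hydroxy-4-methylpent-4-enoate (racemic)
Conditions: LiN(iPr)2 (LDA), THF, −78 °C; AcOH quench
Reagents that add atoms: none
Why: Aldol-type addition of the lithiated diazoacetate to the aldehyde carbonyl is fast at −78 °C, where dipolar cycloaddition to the enal does not compete; the carbinol centre is racemic and is removed in step 2.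

Step 2
Reactants: 3 benzyl 2-diazo-3-hydroxy-4-methylpent-4-enoate
Product: 4 benzyl 2-diazo-4-methyl-3-oxopent-4-enoate
Conditions: Dess–Martin periodinane, NaHCO3, CH2Cl2, 0 °C to rt
Reagents that add atoms: none
Why: Dess–Martin oxidation of α-diazo-β-hydroxy esters to α-diazo-β-keto esters is standard, the alcohol here is also allylic, and the buffer protects the acid-sensitive diazo alcohol.

Step 3
Reactants: 5 2,2-diethoxyacetaldehyde
Product: 6 1,1-dibromo-3,3-diethoxyprop-1-ene
Conditions: CBr4, PPh3, Et3N, CH2Cl2, 0 °C
Reagents that add atoms: carbon tetrabromide, BrC(Br)(Br)Br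
Why: Ramirez dibromo-olefination (first stage of the Corey–Fuchs sequence); the amine keeps the medium non-acidic so that the acetal should survive.

Step 4
Reactants: 7 1-(2,4-dihydroxy-6-methylphenyl)ethanone
Product: 8 1-(4-benzyloxy-2-hydroxy-6-methylphenyl)ethanone
Conditions: BnBr, K2CO3, acetone, reflux
Reagents that add atoms: benzyl bromide, BrCc1ccccc1
Why: Williamson etherification; the 2-hydroxyl is hydrogen-bonded to the acetyl group and the 4-hydroxyl, para to the acyl group, is the more acidic, so mono-benzylation at O-4 is expected.

Step 5
Reactants: 8 1-(4-benzyloxy-2-hydroxy-6-methylphenyl)ethanone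
Product: 10 1-(4-benzyloxy-3,6-dihydroxy-2-methylphenyl)ethanone, via aryl sulfate 9 (not isolated)
Conditions: K2S2O8, aq. NaOH, pyridine, 0 °C to rt; then aq. HCl, Na2SO3, 80 °C
Reagents that add atoms: potassium peroxydisulfate, [K+].[K+].[O-]S(=O)(=O)OOS(=O)(=O)[O-]
Why: Elbs persulfate oxidation: the phenoxide attacks peroxydisulfate through its para carbon to give aryl sulfate 9, which acid hydrolyses. This is the classical entry to 2,5-dihydroxyacetophenones from 2-hydroxy-4,6-disubstituted acetophenones and places the oxygen at the future C-6 of the chromanone.

Step 6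
Reactants: 10 1-(4-benzyloxy-3,6-dihydroxy-2-methylphenyl)ethanone
Product: 11 7-benzyloxy-6-hydroxy-2,2,5-trimethylchroman-4-one
Conditions: acetone, pyrrolidine, toluene, 80 °C, argon
Reagents that add atoms: acetone, CC(C)=O
Why: Kabbe condensation: pyrrolidine mediates aldol condensation of the acetyl group with acetone and the ortho phenol closes the pyranone by oxa-Michael addition. Only the hydroxyl ortho to the acyl group can cyclise, and 2,5-dihydroxyacetophenones are established substrates when air is excluded.

Step 7
Reactants: 11 7-benzyloxy-6-hydroxy-2,2,5-trimethylchroman-4-one; 6 1,1-dibromo-3,3-diethoxyprop-1-ene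
Product: 12 7-benzyloxy-6-[(Z)-1-bromo-3,3-diethoxyprop-1-enyloxy]-2,2,5-trimethylchroman-4-one
Conditions: CuI (10 mol %), 2,2'-bipyridine (20 mol %), K3PO4, toluene, 110 °C
Reagents that add atoms: none
Why: Copper-catalysed Ullmann-type coupling of a phenol with a 1,1-dibromoalkene; the C–Br bond trans to the substituent reacts, so the (Z)-bromoenol ether with H and Br anti is expected, and K3PO4 is mild enough for the chromanone.

Step 8
Reactants: 12 7-benzyloxy-6-[(Z)-1-bromo-3,3-diethoxyprop-1-enyloxy]-2,2,5-trimethylchroman-4-one
Product: 13 7-benzyloxy-6-(3,3-diethoxyprop-1-ynyloxy)-2,2,5-trimethylchroman-4-one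
Conditions: KOtBu (2.2 equiv), THF, −40 to 0 °C
Reagents that add atoms: none
Why: Anti E2 dehydrobromination of the (Z)-bromoenol ether gives the ynol ether; the chromanone is enolised reversibly (hence the extra base) and is returned on quench.

Step 9
Reactants: 13 7-benzyloxy-6-(3,3-diethoxyprop-1-ynyloxy)-2,2,5-trimethylchroman-4-one; 4 benzyl 2-diazo-4-methyl-3-oxopent-4-enoate
Product: 18 benzyl 2-[(7-benzyloxy-2,2,5-trimethyl-4-oxochroman-6-yl)oxy]-3-(diethoxymethyl)-4-hydroxy-6-methylbenzoate, via vinylketene 14 (not isolated), via vinylcyclobutenone 15 (not isolated), via dienylketene 16 (not isolated), via cyclohexadienone 17 (not isolated)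
Conditions: hν (365 nm), 4 added slowly to 13, ClCH2CH2Cl, rt; then 80 °C
Reagents that add atoms: none
Why: Light expels N2 from 4 and the isopropenyl group migrates (Wolff rearrangement) to give the ester-substituted vinylketene 14, whose carbonyl carbon is attacked by the oxygen-activated β-carbon of ynol ether 13 in a regiospecific [2+2] cycloaddition that gives 4-vinylcyclobutenone 15. Ring strain drives thermal 4π electrocyclic opening of 15 to dienylketene 16, and ring A then closes by a thermal 6π electrocyclisation in which the ketene carbon bonds to the terminal CH2, giving cyclohexadienone 17, which tautomerises to phenol 18. The closest known reaction is the Danheiser benzannulation in its diazo ketone (photochemical Wolff) form with alkoxy- and siloxyalkynes. No stereocentre remains in 18; the quaternary centre of 15 is racemic and disappears on ring opening. The required orientation (aryloxy carbon next to the ester carbon, acetal carbon next to the new hydroxyl) follows from the matched polarity of the electrophilic ketene carbon and the nucleophilic alkyne β-carbon. Closure through the ester oxygen ([4+2]) should be slower because an ester carbonyl is a poor heterodiene terminus, as the [2+2] behaviour of alkoxycarbonylketenes towards imines shows. Irradiation at 365 nm, where the chromanone of 13 absorbs little, and slow addition of 4 keep the ketene concentration low and limit dimerisation and O-acylation of 18.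

Step 10
Reactants: 18 benzyl 2-[(7-benzyloxy-2,2,5-trimethyl-4-oxochroman-6-yl)oxy]-3-(diethoxymethyl)-4-hydroxy-6-methylbenzoate
Product: 19 3-(diethoxymethyl)-4-hydroxy-2-[(7-hydroxy-2,2,5-trimethyl-4-oxochroman-6-yl)oxy]-6-methylbenzoic acid
Conditions: H2 (1 atm), Pd/C, EtOAc, rt
Reagents that add atoms: none
Why: Hydrogenolysis of the benzyl ester and the aryl benzyl ether on Pd/C; the aryl ketone and diaryl ether should survive, and partial loss of the acetal is harmless because acetal and aldehyde forms converge in step 11.

Step 11
Reactants: 19 3-(diethoxymethyl)-4-hydroxy-2-[(7-hydroxy-2,2,5-trimethyl-4-oxochroman-6-yl)oxy]-6-methylbenzoic acid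
Product: 21 mollicellin A, via depsidone acetal 20 (not isolated)
Conditions: DCC, CH2Cl2 (high dilution), 0 °C to rt; then 1 M HCl, THF, rt
Reagents that add atoms: water, O
Why: Carbodiimide (Steglich-type) lactonisation: the diaryl ether holds the ring B 7-hydroxyl next to the activated carboxyl, so seven-membered closure should outrun intermolecular acylation; the salicylaldehyde acetal then hydrolyses under mild aqueous acid that leaves the aryl ester intact.

## Compound list

1 | benzyl diazoacetate | [N-]=[N+]=CC(=O)OCc1ccccc1 | starting material
2 | methacrolein (2-methylprop-2-enal) | C=C(C)C=O | starting material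
3 | benzyl 2-diazo-3-hydroxy-4-methylpent-4-enoate (racemic) | C=C(C)C(O)C(=[N+]=[N-])C(=O)OCc1ccccc1 | intermediate
4 | benzyl 2-diazo-4-methyl-3-oxopent-4-enoate | C=C(C)C(=O)C(=[N+]=[N-])C(=O)OCc1ccccc1 | intermediate
5 | 2,2-diethoxyacetaldehyde | CCOC(OCC)C=O | starting material
6 | 1,1-dibromo-3,3-diethoxyprop-1-ene | CCOC(OCC)C=C(Br)Br | intermediate
7 | 1-(2,4-dihydroxy-6-methylphenyl)ethanone | CC(=O)c1c(C)cc(O)cc1O | starting material
8 | 1-(4-benzyloxy-2-hydroxy-6-methylphenyl)ethanone | CC(=O)c1c(C)cc(OCc2ccccc2)cc1O | intermediate
9 | potassium 3-acetyl-6-benzyloxy-4-hydroxy-2-methylphenyl sulfate (not isolated) | CC(=O)c1c(C)c(OS(=O)(=O)[O-])c(OCc2ccccc2)cc1O.[K+] | intermediate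
10 | 1-(4-benzyloxy-3,6-dihydroxy-2-methylphenyl)ethanone | CC(=O)c1c(C)c(O)c(OCc2ccccc2)cc1O | intermediate
11 | 7-benzyloxy-6-hydroxy-2,2,5-trimethylchroman-4-one | Oc1c(OCc2ccccc2)cc2OC(C)(C)CC(=O)c2c1C | intermediate
12 | 7-benzyloxy-6-[(Z)-1-bromo-3,3-diethoxyprop-1-enyloxy]-2,2,5-trimethylchroman-4-one | CCOC(OCC)/C=C(\Br)Oc1c(OCc2ccccc2)cc2OC(C)(C)CC(=O)c2c1C | intermediate
13 | 7-benzyloxy-6-(3,3-diethoxyprop-1-ynyloxy)-2,2,5-trimethylchroman-4-one | CCOC(OCC)C#COc1c(OCc2ccccc2)cc2OC(C)(C)CC(=O)c2c1C | intermediate
14 | benzyl 3-methyl-2-(oxomethylidene)but-3-enoate, the vinylketene (not isolated) | C=C(C)C(=C=O)C(=O)OCc1ccccc1 | intermediate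
15 | benzyl 2-[(7-benzyloxy-2,2,5-trimethyl-4-oxochroman-6-yl)oxy]-3-(diethoxymethyl)-4-oxo-1-(prop-1-en-2-yl)cyclobut-2-ene-1-carboxylate (racemic, not isolated) | C=C(C)C1(C(=O)OCc2ccccc2)C(=O)C(C(OCC)OCC)=C1Oc1c(OCc2ccccc2)cc2OC(C)(C)CC(=O)c2c1C | intermediate
16 | benzyl (2Z)-3-[(7-benzyloxy-2,2,5-trimethyl-4-oxochroman-6-yl)oxy]-4-(diethoxymethyl)-5-oxo-2-(prop-1-en-2-yl)penta-2,4-dienoate, the dienylketene (not isolated) | O=C=C(C(OCC)OCC)/C(Oc1c(OCc2ccccc2)cc2OC(C)(C)CC(=O)c2c1C)=C(\C(C)=C)C(=O)OCc1ccccc1 | intermediate
17 | benzyl 6-[(7-benzyloxy-2,2,5-trimethyl-4-oxochroman-6-yl)oxy]-5-(diethoxymethyl)-2-methyl-4-oxocyclohexa-1,5-diene-1-carboxylate, keto tautomer of 18 (not isolated) | O=C1CC(C)=C(C(=O)OCc2ccccc2)C(Oc2c(OCc3ccccc3)cc3OC(C)(C)CC(=O)c3c2C)=C1C(OCC)OCC | intermediate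
18 | benzyl 2-[(7-benzyloxy-2,2,5-trimethyl-4-oxochroman-6-yl)oxy]-3-(diethoxymethyl)-4-hydroxy-6-methylbenzoate | O=C(OCc1ccccc1)c1c(C)cc(O)c(C(OCC)OCC)c1Oc1c(OCc2ccccc2)cc2OC(C)(C)CC(=O)c2c1C | intermediate
19 | 3-(diethoxymethyl)-4-hydroxy-2-[(7-hydroxy-2,2,5-trimethyl-4-oxochroman-6-yl)oxy]-6-methylbenzoic acid | O=C(O)c1c(C)cc(O)c(C(OCC)OCC)c1Oc1c(O)cc2OC(C)(C)CC(=O)c2c1C | intermediate
20 | mollicellin A diethyl acetal, the depsidone with CH(OEt)2 in place of CHO (not isolated) | Cc1cc(O)c(C(OCC)OCC)c2c1C(=O)Oc1cc3c(c(C)c1O2)C(=O)CC(C)(C)O3 | intermediate
21 | mollicellin A | Cc1cc(O)c(C=O)c2c1C(=O)Oc1cc3c(c(C)c1O2)C(=O)CC(C)(C)O3 | target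

## Step count and least certain steps

Total: 11 steps. Longest linear sequence: 8 steps (from 7 through steps 4 to 11).

**Step 9 (key step).** The most likely failure is capture of ketene 14 by something other than the [2+2] addition. The ynol ether 13 carries a hindered aryloxy group and an inductively withdrawing acetal, so it is only a modest nucleophile. Ketene dimerisation, closure of the ketene–alkyne adduct through the ester oxygen, or absorption of light by the chromanone of 13 (inner filter, sensitised carbene chemistry of 4) could then outrun the benzannulation. The fallback leaves ketene chemistry, sets out from 11 and comes back at 19; it forms the diaryl ether by nucleophilic aromatic substitution on a separately made ring A fluoride. Purchased 2,6-difluoro-4-methylbenzaldehyde is converted with HC(OEt)3 and catalytic TsOH into 2-(diethoxymethyl)-1,3-difluoro-5-methylbenzene F1. Fluorine-directed ortho-lithiation (s-BuLi, THF, −78 °C; the two ring hydrogens are equivalent), trapping with benzyl chloroformate and acidic work-up should give benzyl 2,4-difluoro-3-formyl-6-methylbenzoate F2. Benzyl alcohol and K2CO3 should displace the less hindered fluoride para to the ester to give benzyl 4-benzyloxy-2-fluoro-3-formyl-6-methylbenzoate F3. The remaining fluoride, activated by the ortho formyl and ortho ester groups, is displaced by the phenoxide of 11 (Cs2CO3, DMF) to give benzyl 4-benzyloxy-2-[(7-benzyloxy-2,2,5-trimethyl-4-oxochroman-6-yl)oxy]-3-formyl-6-methylbenzoate F4. Acetalisation (HC(OEt)3, EtOH, TsOH) gives the corresponding diethyl acetal, benzyl 4-benzyloxy-2-[(7-benzyloxy-2,2,5-trimethyl-4-oxochroman-6-yl)oxy]-3-(diethoxymethyl)-6-methylbenzoate F5, and hydrogenolysis of its three benzyl groups (H2, Pd/C) gives 19.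

**Step 7.** The phenol of 11 has two ortho substituents and 6 is an alkyl-type dibromoalkene. Slow C–O coupling is therefore the main danger, with base-induced dehydrobromination of 6 and over-reaction to a ketene acetal taking over. The fallback sets out from 11 and comes back at 13, so it also replaces step 8. It uses the dichlorovinyl ether route, which is insensitive to hindrance at the phenol. Trichloroethylene, K2CO3 and DMF at 70 °C give 7-benzyloxy-6-[(E)-1,2-dichloroethenyloxy]-2,2,5-trimethylchroman-4-one F6. The ketone is masked with TBSOTf and Et3N as the silyl enol ether tert-butyl{[7-benzyloxy-6-[(E)-1,2-dichloroethenyloxy]-2,2,5-trimethyl-2H-chromen-4-yl]oxy}dimethylsilane F7. n-BuLi (2.2 equiv, THF, −78 °C) converts the dichlorovinyl ether into the lithium aryloxyacetylide, which after transmetalation with MgBr2·OEt2 is trapped with diethyl phenyl orthoformate to give tert-butyl{[7-benzyloxy-6-(3,3-diethoxyprop-1-ynyloxy)-2,2,5-trimethyl-2H-chromen-4-yl]oxy}dimethylsilane F8. Buffered TBAF releases the ketone and gives 13.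

**Step 5.** Elbs oxidations typically stop at partial conversion. Here the para position is flanked by a methyl and a benzyloxy group, so slow attack on peroxydisulfate and competing radical oxidation of the electron-rich ring or of the product hydroquinone are the likely losses. The fallback sets out from 8 and comes back at 10. Teuber oxidation with (KSO3)2NO in buffered aqueous acetone takes the phenol to the para-quinone 2-acetyl-5-benzyloxy-3-methylcyclohexa-2,5-diene-1,4-dione F9, and Na2S2O4 reduces this to 10.

**Step 10.** The carboxylic acid formed during hydrogenolysis can cleave the ortho-hydroxy acetal. The freed salicylaldehyde, or the benzylic C–O bonds of the acetal, may then be reduced over Pd/C. The fallback sets out from 18 and comes back at 21 without any reductant. BCl3 with pentamethylbenzene in CH2Cl2 at −78 °C should remove both benzyl groups and the acetal, giving 3-formyl-4-hydroxy-2-[(7-hydroxy-2,2,5-trimethyl-4-oxochroman-6-yl)oxy]-6-methylbenzoic acid F10. DCC lactonisation as in step 11, without the hydrolysis stage, then gives 21.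

## Further compounds

F1 | step 9 | 2-(diethoxymethyl)-1,3-difluoro-5-methylbenzene | CCOC(OCC)c1c(F)cc(C)cc1F
F2 | step 9 | benzyl 2,4-difluoro-3-formyl-6-methylbenzoate | O=Cc1c(F)cc(C)c(C(=O)OCc2ccccc2)c1F
F3 | step 9 | benzyl 4-benzyloxy-2-fluoro-3-formyl-6-methylbenzoate | O=Cc1c(OCc2ccccc2)cc(C)c(C(=O)OCc2ccccc2)c1F
F4 | step 9 | benzyl 4-benzyloxy-2-[(7-benzyloxy-2,2,5-trimethyl-4-oxochroman-6-yl)oxy]-3-formyl-6-methylbenzoate | O=Cc1c(OCc2ccccc2)cc(C)c(C(=O)OCc2ccccc2)c1Oc1c(OCc2ccccc2)cc2OC(C)(C)CC(=O)c2c1C
F5 | step 9 | benzyl 4-benzyloxy-2-[(7-benzyloxy-2,2,5-trimethyl-4-oxochroman-6-yl)oxy]-3-(diethoxymethyl)-6-methylbenzoate | CCOC(OCC)c1c(OCc2ccccc2)cc(C)c(C(=O)OCc2ccccc2)c1Oc1c(OCc2ccccc2)cc2OC(C)(C)CC(=O)c2c1C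
F6 | step 7 | 7-benzyloxy-6-[(E)-1,2-dichloroethenyloxy]-2,2,5-trimethylchroman-4-one | Cl/C=C(/Cl)Oc1c(OCc2ccccc2)cc2OC(C)(C)CC(=O)c2c1C
F7 | step 7 | tert-butyl{[7-benzyloxy-6-[(E)-1,2-dichloroethenyloxy]-2,2,5-trimethyl-2H-chromen-4-yl]oxy}dimethylsilane | Cl/C=C(/Cl)Oc1c(OCc2ccccc2)cc2OC(C)(C)C=C(O[Si](C)(C)C(C)(C)C)c2c1C
F8 | step 7 | tert-butyl{[7-benzyloxy-6-(3,3-diethoxyprop-1-ynyloxy)-2,2,5-trimethyl-2H-chromen-4-yl]oxy}dimethylsilane | CCOC(OCC)C#COc1c(OCc2ccccc2)cc2OC(C)(C)C=C(O[Si](C)(C)C(C)(C)C)c2c1C
F9 | step 5 | 2-acetyl-5-benzyloxy-3-methylcyclohexa-2,5-diene-1,4-dione | CC(=O)C1=C(C)C(=O)C(OCc2ccccc2)=CC1=O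
F10 | step 10 | 3-formyl-4-hydroxy-2-[(7-hydroxy-2,2,5-trimethyl-4-oxochroman-6-yl)oxy]-6-methylbenzoic acid | Cc1cc(O)c(C=O)c(Oc2c(O)cc3OC(C)(C)CC(=O)c3c2C)c1C(=O)O
A1 | alternative 1 | 3-hydroxy-5-methyl-4-(3-methylbut-2-enoyl)phenyl 3-formyl-2,4-dihydroxy-6-methylbenzoate (the depside) | Cc1cc(O)c(C=O)c(O)c1C(=O)Oc1cc(O)c(C(=O)C=C(C)C)c(C)c1
A2 | alternative 1 | pyranone-opened mollicellin A (depsidone with free ring B phenol and 3-methylbut-2-enoyl ketone) | Cc1cc(O)c(C=O)c2c1C(=O)Oc1cc(O)c(C(=O)C=C(C)C)c(C)c1O2
A3 | alternative 2 | 6-(3,3-diethoxyprop-1-ynyloxy)-2,2,5-trimethyl-4-oxochroman-7-yl but-2-ynoate (the tethered diyne) | CCOC(OCC)C#COc1c(OC(=O)C#CC)cc2OC(C)(C)CC(=O)c2c1C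
A4 | alternative 2 | ethoxy(trimethylsilyl)acetylene | CCOC#C[Si](C)(C)C
A5 | alternative 2 | depsidone with ring A ethyl ether, C-trimethylsilyl group and diethyl acetal | Cc1c([Si](C)(C)C)c(OCC)c(C(OCC)OCC)c2c1C(=O)Oc1cc3c(c(C)c1O2)C(=O)CC(C)(C)O3
A6 | alternative 3 | benzyl 4-[(7-benzyloxy-2,2,5-trimethyl-4-oxochroman-6-yl)oxy]-5-(dimethoxymethyl)-2-methyl-6-oxo-6H-pyran-3-carboxylate (the aryloxypyrone) | COC(OC)C1=C(Oc2c(OCc3ccccc3)cc3OC(C)(C)CC(=O)c3c2C)C(C(=O)OCc2ccccc2)=C(C)OC1=O
A7 | alternative 3 | ethoxyacetylene | CCOC#C
A8 | alternative 3 | benzyl 2-[(7-benzyloxy-2,2,5-trimethyl-4-oxochroman-6-yl)oxy]-3-(dimethoxymethyl)-4-ethoxy-6-methylbenzoate | O=C(OCc1ccccc1)c1c(C)cc(OCC)c(C(OC)OC)c1Oc1c(OCc2ccccc2)cc2OC(C)(C)CC(=O)c2c1C
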